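**Retrosynthetic overview**
1. Both C3–aryl bonds of the two trans-2-aryl-2,3-dihydrobenzofurans are cut by decarboxylative arylation (C3′–resorcinol ring last, C3–C5′ as the fragment union). This leaves two 2-aryl-2,3-dihydrobenzofuran-3-carboxylates.
2. Each carboxylate is the ring-contracted isomer of a flavanone. The lower ester 11 comes from (2R)-flavanone 8 by oxidative 1,2-shift of ring C carbon C4a from C4 to C3, which makes C3a′–C3′ and closes the lower dihydrofuran ring. The upper ester comes the same way from chiral-pool (S)-naringenin (C2 → C2 (S); 7-OH → C6–OH; 5-OH → triflate → styryl; 4′-OH → 4-hydroxyphenyl).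
3. Enabling feature: in the lower unit, O1′–C2′(aryl)–C3′ is tied to ring C through C7a′ and C3a′, and C3′ carries exactly one further carbon substituent. Putting one carbon back between C3′ and C3a′ gives a 2-arylchroman-4-one whose C8 oxygen (ortho to O1) is the C7′ phenol and whose C6 (para to O1) is the attachment point C5′.
4. Ring order: pyranone of chromone 5 → flavanone 8 → lower dihydrofuran (step 6); naringenin pyranone → upper dihydrofuran (step 10); then stilbene, union, resorcinol ring, deprotection.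

Key step: step 6

Remark: the target is read as (2S,3S) in the upper and (2R,3R) in the lower dihydrobenzofuran, both trans. (S)-Naringenin is assumed to be purchasable enantiopure and not to racemise (via the chalcone) under the neutral or pyridine-buffered conditions of steps 7 to 9. Ring A = benzo ring of the upper unit, ring C = benzo ring of the lower unit (primed locants); Bn = benzyl, Ts = 4-methylbenzenesulfonyl, Tf = trifluoromethanesulfonyl, NHP = N-hydroxyphthalimide, dtbbpy = 4,4′-di-tert-butyl-2,2′-bipyridine.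

**Lower fragment**

Step 1
Reactants: 1 1-(2,3-dihydroxyphenyl)ethan-1-one
Product: 2 1-[3-(benzyloxy)-2-hydroxyphenyl]ethan-1-one
Conditions: NaH (2.1 equiv), DMSO, 20 °C; BnBr (1.0 equiv); aq. HCl
Reagents that add atoms: benzyl bromide, BrCc1ccccc1
Why: In the dianion the non-chelated C3 phenoxide is the more nucleophilic oxygen, so one equivalent of benzyl bromide should give the 3-O-benzyl ether (Williamson ether synthesis on a dianion).

Step 2
Reactants: 2 1-[3-(benzyloxy)-2-hydroxyphenyl]ethan-1-one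
Product: 3 1-[3-(benzyloxy)-5-bromo-2-hydroxyphenyl]ethan-1-one
Conditions: NBS (1.05 equiv), MeCN, 0 °C to 20 °C
Reagents that add atoms: N-bromosuccinimide, O=C1CCC(=O)N1Br
Why: Electrophilic aromatic bromination should go para to the free hydroxyl, the strongest director on the ring.

Step 3
Reactants: 3 1-[3-(benzyloxy)-5-bromo-2-hydroxyphenyl]ethan-1-one
Product: 5 8-(benzyloxy)-6-bromo-4H-chromen-4-one, via enaminone 4 (not isolated)
Conditions: Me2NCH(OMe)2, toluene, 100 °C; then conc. HCl, CH2Cl2, 20 °C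
Reagents that add atoms: N,N-dimethylformamide dimethyl acetal, COC(OC)N(C)C
Why: Condensation of the methyl ketone with the amide acetal gives the enaminone, and acid-promoted addition of the phenol with loss of dimethylamine closes the pyranone ring (enaminone route to chromones).

Step 4
Reactants: 6 (4-hydroxyphenyl)boronic acid
Product: 7 [4-(tosyloxy)phenyl]boronic acid
Conditions: TsCl, K2CO3, THF/H2O, 0 °C to 20 °C; then aq. HCl to pH 4
Reagents that add atoms: 4-methylbenzenesulfonyl chloride, Cc1ccc(cc1)S(Cl)(=O)=O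
Why: Schotten–Baumann sulfonylation of the phenolate should proceed while the boronic acid survives aqueous carbonate.

Step 5
Reactants: 5 8-(benzyloxy)-6-bromo-4H-chromen-4-one; 7 [4-(tosyloxy)phenyl]boronic acid
Product: 8 (2R)-8-(benzyloxy)-6-bromo-2-[4-(tosyloxy)phenyl]chroman-4-one
Conditions: Pd(OCOCF3)2 (5 mol %), (S)-t-BuPyOx (6 mol %), NH4PF6 (30 mol %), H2O (5 equiv), ClCH2CH2Cl, 60 °C
Reagents that add atoms: none
Why: This is the cationic divalent-palladium/pyridine-oxazoline asymmetric conjugate addition of an arylboronic acid to a chromone, in which the ligand-controlled face of aryl transfer should set C2 as R (the S ligand is expected to do so by analogy with cyclic enones, the antipode being used otherwise) and the divalent-palladium cycle should leave the C–Br bond alone.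

Step 6
Reactants: 8 (2R)-8-(benzyloxy)-6-bromo-2-[4-(tosyloxy)phenyl]chroman-4-one
Product: 11 methyl (2R,3R)-7-(benzyloxy)-5-bromo-2-[4-(tosyloxy)phenyl]-2,3-dihydro-1-benzofuran-3-carboxylate, via enol ether 9 (not isolated), via iodane 10 (not isolated)
Conditions: PhI(OAc)2 (1.2 equiv), H2SO4, HC(OMe)3, 0 °C to 20 °C; aq. NaHCO3
Reagents that add atoms: trimethyl orthoformate, COC(OC)OC; water (work-up), O
Why: Acid and orthoformate should turn the C4 ketone into enol ether 9; the trivalent-iodine electrophile then adds to C3 anti to the C2 aryl and methanol re-adds at C4 to give iodane 10, whose equatorial C3–I bond is anti-periplanar to C4–C4a, so ring C carbon C4a shifts from C4 to C3 with loss of iodobenzene and the dimethoxycarbenium ion left at C4 ends as the methyl ester. The closest known reaction type is the hypervalent-iodine oxidative ring contraction of flavanones to methyl trans-2-aryl-2,3-dihydrobenzofuran-3-carboxylates. The lower dihydrofuran ring is closed by this 1,2-aryl shift: the ipso carbon bridges to C3 through a phenonium-like three-membered transition state (3-exo-tet) and the C4–C4a bond breaks, a six-to-five ring contraction. C2′ is not touched and stays R, and C3′ is set by inversion at C3 (C4a enters anti to iodine, which sat trans to the aryl), which places the carboxyl trans to the C2′ aryl, also the thermodynamic arrangement. The step needs migration of ring C in preference to migration of the C2 aryl (isoflavone formation) or simple dehydrogenation to the flavone. This is secured by the tosylate, which makes the C2 aryl electron-poor, and by O1 ortho to C4a, which stabilises the bridged cation, while bromide and benzyl ether are spectators.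

**Upper fragment**

Step 7
Reactants: 12 (2S)-naringenin [(2S)-5,7-dihydroxy-2-(4-hydroxyphenyl)chroman-4-one]
Product: 13 (2S)-7-(benzyloxy)-5-hydroxy-2-(4-hydroxyphenyl)chroman-4-one
Conditions: BnOH (1.05 equiv), PPh3, DIAD, THF, 0 °C to 20 °C
Reagents that add atoms: benzyl alcohol, OCc1ccccc1
Why: The Mitsunobu etherification should select the most acidic phenol (7-OH, a vinylogous acid) under neutral conditions, so the base-labile C2 centre is not exposed to ring opening.

Step 8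
Reactants: 13 (2S)-7-(benzyloxy)-5-hydroxy-2-(4-hydroxyphenyl)chroman-4-one
Product: 14 (2S)-7-(benzyloxy)-5-hydroxy-2-[4-(tosyloxy)phenyl]chroman-4-one
Conditions: TsCl (1.1 equiv), pyridine, CH2Cl2, 0 °C
Reagents that add atoms: 4-methylbenzenesulfonyl chloride, Cc1ccc(cc1)S(Cl)(=O)=O
Why: The free 4′-phenol should be sulfonylated while the 5-OH, hydrogen-bonded to the ketone, stays inert.

Step 9
Reactants: 14 (2S)-7-(benzyloxy)-5-hydroxy-2-[4-(tosyloxy)phenyl]chroman-4-one
Product: 15 (2S)-7-(benzyloxy)-2-[4-(tosyloxy)phenyl]-5-(triflyloxy)chroman-4-one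
Conditions: Tf2O, pyridine, CH2Cl2, −20 °C to 0 °C
Reagents that add atoms: trifluoromethanesulfonic anhydride, O=S(=O)(OS(=O)(=O)C(F)(F)F)C(F)(F)F
Why: The chelated 5-phenol should be sulfonylated by the strongly electrophilic anhydride, as is standard for 5-hydroxyflavonoids.

Step 10
Reactants: 15 (2S)-7-(benzyloxy)-2-[4-(tosyloxy)phenyl]-5-(triflyloxy)chroman-4-one
Product: 18 methyl (2S,3S)-6-(benzyloxy)-2-[4-(tosyloxy)phenyl]-4-(triflyloxy)-2,3-dihydro-1-benzofuran-3-carboxylate, via enol ether 16 (not isolated), via iodane 17 (not isolated)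
Conditions: PhI(OAc)2 (1.2 equiv), H2SO4, HC(OMe)3, 0 °C to 20 °C; aq. NaHCO3
Reagents that add atoms: trimethyl orthoformate, COC(OC)OC; water (work-up), O
Why: The same oxidative 1,2-aryl shift as in step 6 should contract the pyranone ring, with ring A (O1 ortho and benzyloxy para to the migrating carbon) migrating in preference to the tosylated C2 aryl, C2 kept as S and the ester placed trans by the anti-periplanar shift.

Step 11
Reactants: 18 methyl (2S,3S)-6-(benzyloxy)-2-[4-(tosyloxy)phenyl]-4-(triflyloxy)-2,3-dihydro-1-benzofuran-3-carboxylate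
Product: 19 (2S,3S)-6-(benzyloxy)-2-[4-(tosyloxy)phenyl]-4-(triflyloxy)-2,3-dihydro-1-benzofuran-3-carboxylic acid
Conditions: Me3SnOH (6 equiv), ClCH2CH2Cl, 75 °C; aq. HCl
Reagents that add atoms: trimethyltin hydroxide, C[Sn](C)(C)O
Why: This mild methyl-ester cleavage should avoid enolisation at C3, and with it β-elimination of the ring oxygen and loss of the C2 configuration, and should leave the aryl sulfonates intact.

Step 12
Reactants: 20 1-(benzyloxy)-4-ethynylbenzene
Product: 21 2-{(E)-2-[4-(benzyloxy)phenyl]ethenyl}-4,4,5,5-tetramethyl-1,3,2-dioxaborolane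
Conditions: pinacolborane (1.2 equiv), Cp2Zr(H)Cl (5 mol %), Et3N (10 mol %), 60 °C
Reagents that add atoms: pinacolborane, CC1(C)OBOC1(C)C
Why: Catalysed syn-hydroboration of the terminal alkyne should give the E-alkenylboronate with boron on the terminal carbon.

Step 13
Reactants: 19 (2S,3S)-6-(benzyloxy)-2-[4-(tosyloxy)phenyl]-4-(triflyloxy)-2,3-dihydro-1-benzofuran-3-carboxylic acid; 21 2-{(E)-2-[4-(benzyloxy)phenyl]ethenyl}-4,4,5,5-tetramethyl-1,3,2-dioxaborolane
Product: 22 (2S,3S)-6-(benzyloxy)-4-{(E)-2-[4-(benzyloxy)phenyl]ethenyl}-2-[4-(tosyloxy)phenyl]-2,3-dihydro-1-benzofuran-3-carboxylic acid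
Conditions: Pd(dppf)Cl2 (5 mol %), K2CO3 (4 equiv), 1,4-dioxane/H2O, 80 °C; aq. HCl
Reagents that add atoms: none
Why: Suzuki–Miyaura coupling of the aryl triflate should proceed with retention of alkene geometry, the substrate reacting as its carboxylate (which blocks deprotonation at C3) and the tosylate being inert toward this catalyst.

Step 14
Reactants: 22 (2S,3S)-6-(benzyloxy)-4-{(E)-2-[4-(benzyloxy)phenyl]ethenyl}-2-[4-(tosyloxy)phenyl]-2,3-dihydro-1-benzofuran-3-carboxylic acid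
Product: 23 1,3-dioxoisoindolin-2-yl (2S,3S)-6-(benzyloxy)-4-{(E)-2-[4-(benzyloxy)phenyl]ethenyl}-2-[4-(tosyloxy)phenyl]-2,3-dihydro-1-benzofuran-3-carboxylate
Conditions: N-hydroxyphthalimide, DIC, CH2Cl2, 0 °C to 20 °C (no amine base)
Reagents that add atoms: N-hydroxyphthalimide, O=C1c2ccccc2C(=O)N1O
Why: Carbodiimide esterification should give the redox-active ester, and leaving out amine base avoids enolisation of the activated ester.

**Union and completion**

Step 15
Reactants: 23 1,3-dioxoisoindolin-2-yl (2S,3S)-6-(benzyloxy)-4-{(E)-2-[4-(benzyloxy)phenyl]ethenyl}-2-[4-(tosyloxy)phenyl]-2,3-dihydro-1-benzofuran-3-carboxylate; 11 methyl (2R,3R)-7-(benzyloxy)-5-bromo-2-[4-(tosyloxy)phenyl]-2,3-dihydro-1-benzofuran-3-carboxylate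
Product: 24 methyl (2R,3R)-7-(benzyloxy)-5-[(2S,3S)-6-(benzyloxy)-4-{(E)-2-[4-(benzyloxy)phenyl]ethenyl}-2-[4-(tosyloxy)phenyl]-2,3-dihydro-1-benzofuran-3-yl]-2-[4-(tosyloxy)phenyl]-2,3-dihydro-1-benzofuran-3-carboxylate
Conditions: NiBr2·glyme (20 mol %), dtbbpy (20 mol %), Zn (3 equiv), DMA, 25 °C
Reagents that add atoms: none
Why: In this nickel-catalysed decarboxylative cross-electrophile coupling, single-electron reduction of the NHP ester releases CO2 and the planar C3 benzylic radical, which should be captured by the aryl–nickel species from 11 on the face anti to the C2 aryl, so that the C3–C5′ bond forms trans (3S) while the ring C2–O bond, lying in the nodal plane of the radical, is not cleaved.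

Step 16
Reactants: 24 methyl (2R,3R)-7-(benzyloxy)-5-[(2S,3S)-6-(benzyloxy)-4-{(E)-2-[4-(benzyloxy)phenyl]ethenyl}-2-[4-(tosyloxy)phenyl]-2,3-dihydro-1-benzofuran-3-yl]-2-[4-(tosyloxy)phenyl]-2,3-dihydro-1-benzofuran-3-carboxylate
Product: 25 the corresponding (2R,3R)-2,3-dihydro-1-benzofuran-3-carboxylic acid (lower C3′–CO2H, all else unchanged)
Conditions: Me3SnOH (8 equiv), ClCH2CH2Cl, 75 °C; aq. HCl
Reagents that add atoms: trimethyltin hydroxide, C[Sn](C)(C)O
Why: The same mild methyl-ester cleavage as in step 11 should free the second carboxyl without base-induced opening of the lower dihydrofuran and without touching tosylates, benzyl ethers or the stilbene.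

Step 17
Reactants: 25 the lower C3′ carboxylic acid
Product: 26 the 1,3-dioxoisoindolin-2-yl ester of acid 25
Conditions: N-hydroxyphthalimide, DIC, CH2Cl2, 0 °C to 20 °C
Reagents that add atoms: N-hydroxyphthalimide, O=C1c2ccccc2C(=O)N1O
Why: Carbodiimide esterification should give the second redox-active ester under base-free conditions.

Step 18
Reactants: 26 the 1,3-dioxoisoindolin-2-yl ester of acid 25; 27 1,3-bis(benzyloxy)-5-bromobenzene
Product: 28 (2S,3S)-6-(benzyloxy)-4-{(E)-2-[4-(benzyloxy)phenyl]ethenyl}-3-{(2R,3R)-7-(benzyloxy)-3-[3,5-bis(benzyloxy)phenyl]-2-[4-(tosyloxy)phenyl]-2,3-dihydro-1-benzofuran-5-yl}-2-[4-(tosyloxy)phenyl]-2,3-dihydro-1-benzofuran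
Conditions: NiBr2·glyme (20 mol %), dtbbpy (20 mol %), Zn (3 equiv), DMA, 25 °C
Reagents that add atoms: none
Why: The same nickel-catalysed decarboxylative cross-electrophile coupling should deliver the resorcinol ring to the C3′ radical anti to the C2′ aryl and so set C3′ as R (trans).

Step 19
Reactants: 28 the penta-O-benzyl di-O-tosyl precursor
Product: 29 4,4′-bis-phenol: compound 28 with both tosyloxy groups replaced by hydroxyl
Conditions: KOH (10 equiv), MeOH/THF, 60 °C, argon; aq. HCl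
Reagents that add atoms: none
Why: Hydroxide should attack sulfur of the two aryl sulfonates (S–O cleavage) and free the 4-hydroxyphenyl groups while benzyl ethers, stilbene and both dihydrofurans, which no longer carry an acidifying group, are left alone.

Step 20
Reactants: 29 the penta-O-benzyl bis-phenol
Product: 30 5-[(2R,3R)-7-hydroxy-5-{(2S,3S)-6-hydroxy-2-(4-hydroxyphenyl)-4-[(E)-2-(4-hydroxyphenyl)ethenyl]-2,3-dihydro-1-benzofuran-3-yl}-2-(4-hydroxyphenyl)-2,3-dihydro-1-benzofuran-3-yl]benzene-1,3-diol (CNP0172909.1)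
Conditions: BCl3 (excess), pentamethylbenzene (excess), CH2Cl2, −78 °C; MeOH quench at −78 °C
Reagents that add atoms: none
Why: BCl3-mediated debenzylation with pentamethylbenzene as a non-basic benzyl-cation scavenger at low temperature should cleave all five benzyl ethers without protonating the stilbene or ionising the dihydrofuran C2–O bonds.

**Compound list**
1 | 1-(2,3-dihydroxyphenyl)ethan-1-one | CC(=O)c1cccc(O)c1O | starting material
2 | 1-[3-(benzyloxy)-2-hydroxyphenyl]ethan-1-one | CC(=O)c1cccc(OCc2ccccc2)c1O | intermediate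
3 | 1-[3-(benzyloxy)-5-bromo-2-hydroxyphenyl]ethan-1-one | CC(=O)c1cc(Br)cc(OCc2ccccc2)c1O | intermediate
4 | (E)-1-[3-(benzyloxy)-5-bromo-2-hydroxyphenyl]-3-(dimethylamino)prop-2-en-1-one | CN(C)/C=C/C(=O)c1cc(Br)cc(OCc2ccccc2)c1O | intermediate
5 | 8-(benzyloxy)-6-bromo-4H-chromen-4-one | O=c1ccoc2c(OCc3ccccc3)cc(Br)cc12 | intermediate
6 | (4-hydroxyphenyl)boronic acid | OB(O)c1ccc(O)cc1 | starting material
7 | [4-(tosyloxy)phenyl]boronic acid | Cc1ccc(cc1)S(=O)(=O)Oc1ccc(cc1)B(O)O | intermediate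
8 | (2R)-8-(benzyloxy)-6-bromo-2-[4-(tosyloxy)phenyl]chroman-4-one | O=C1C[C@H](c2ccc(OS(=O)(=O)c3ccc(C)cc3)cc2)Oc2c(OCc3ccccc3)cc(Br)cc21 | intermediate
9 | (2R)-8-(benzyloxy)-6-bromo-4-methoxy-2-[4-(tosyloxy)phenyl]-2H-chromene | COC1=C[C@H](c2ccc(OS(=O)(=O)c3ccc(C)cc3)cc2)Oc2c(OCc3ccccc3)cc(Br)cc21 | intermediate
10 | (2S,3S)-3-[acetoxy(phenyl)-λ3-iodanyl]-8-(benzyloxy)-6-bromo-4,4-dimethoxy-2-[4-(tosyloxy)phenyl]chromane (2,3-trans; C2 unchanged in space) | COC1(OC)[C@@H](I(OC(C)=O)c2ccccc2)[C@H](c2ccc(OS(=O)(=O)c3ccc(C)cc3)cc2)Oc2c(OCc3ccccc3)cc(Br)cc21 | intermediate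
11 | methyl (2R,3R)-7-(benzyloxy)-5-bromo-2-[4-(tosyloxy)phenyl]-2,3-dihydro-1-benzofuran-3-carboxylate | Brc1cc(OCc3ccccc3)c2c(c1)[C@@H](C(=O)OC)[C@H](c1ccc(OS(=O)(=O)c3ccc(C)cc3)cc1)O2 | intermediate
12 | (2S)-naringenin | O=C1C[C@@H](c2ccc(O)cc2)Oc2cc(O)cc(O)c21 | starting material
13 | (2S)-7-(benzyloxy)-5-hydroxy-2-(4-hydroxyphenyl)chroman-4-one | O=C1C[C@@H](c2ccc(O)cc2)Oc2cc(OCc3ccccc3)cc(O)c21 | intermediate
14 | (2S)-7-(benzyloxy)-5-hydroxy-2-[4-(tosyloxy)phenyl]chroman-4-one | O=C1C[C@@H](c2ccc(OS(=O)(=O)c3ccc(C)cc3)cc2)Oc2cc(OCc3ccccc3)cc(O)c21 | intermediate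
15 | (2S)-7-(benzyloxy)-2-[4-(tosyloxy)phenyl]-5-(triflyloxy)chroman-4-one | O=C1C[C@@H](c2ccc(OS(=O)(=O)c3ccc(C)cc3)cc2)Oc2cc(OCc3ccccc3)cc(OS(=O)(=O)C(F)(F)F)c21 | intermediate
16 | (2S)-7-(benzyloxy)-4-methoxy-2-[4-(tosyloxy)phenyl]-5-(triflyloxy)-2H-chromene | COC1=C[C@@H](c2ccc(OS(=O)(=O)c3ccc(C)cc3)cc2)Oc2cc(OCc3ccccc3)cc(OS(=O)(=O)C(F)(F)F)c21 | intermediate
17 | (2R,3R)-3-[acetoxy(phenyl)-λ3-iodanyl]-7-(benzyloxy)-4,4-dimethoxy-2-[4-(tosyloxy)phenyl]-5-(triflyloxy)chromane (2,3-trans) | COC1(OC)[C@H](I(OC(C)=O)c2ccccc2)[C@@H](c2ccc(OS(=O)(=O)c3ccc(C)cc3)cc2)Oc2cc(OCc3ccccc3)cc(OS(=O)(=O)C(F)(F)F)c21 | intermediate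
18 | methyl (2S,3S)-6-(benzyloxy)-2-[4-(tosyloxy)phenyl]-4-(triflyloxy)-2,3-dihydro-1-benzofuran-3-carboxylate | FC(F)(F)S(=O)(=O)Oc1cc(OCc2ccccc2)cc2c1[C@H](C(=O)OC)[C@@H](c1ccc(OS(=O)(=O)c3ccc(C)cc3)cc1)O2 | intermediate
19 | (2S,3S)-6-(benzyloxy)-2-[4-(tosyloxy)phenyl]-4-(triflyloxy)-2,3-dihydro-1-benzofuran-3-carboxylic acid | FC(F)(F)S(=O)(=O)Oc1cc(OCc2ccccc2)cc2c1[C@H](C(=O)O)[C@@H](c1ccc(OS(=O)(=O)c3ccc(C)cc3)cc1)O2 | intermediate
20 | 1-(benzyloxy)-4-ethynylbenzene | C#Cc1ccc(OCc2ccccc2)cc1 | starting material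
21 | 2-{(E)-2-[4-(benzyloxy)phenyl]ethenyl}-4,4,5,5-tetramethyl-1,3,2-dioxaborolane | CC1(C)OB(/C=C/c2ccc(OCc3ccccc3)cc2)OC1(C)C | intermediate
22 | (2S,3S)-6-(benzyloxy)-4-{(E)-2-[4-(benzyloxy)phenyl]ethenyl}-2-[4-(tosyloxy)phenyl]-2,3-dihydro-1-benzofuran-3-carboxylic acid | c1ccccc1COc1ccc(/C=C/c2cc(OCc3ccccc3)cc3c2[C@H](C(=O)O)[C@@H](c2ccc(OS(=O)(=O)c4ccc(C)cc4)cc2)O3)cc1 | intermediate
23 | 1,3-dioxoisoindolin-2-yl ester of acid 22 | c1ccccc1COc1ccc(/C=C/c2cc(OCc3ccccc3)cc3c2[C@H](C(=O)ON5C(=O)c6ccccc6C5=O)[C@@H](c2ccc(OS(=O)(=O)c4ccc(C)cc4)cc2)O3)cc1 | intermediate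
24 | methyl (2R,3R)-7-(benzyloxy)-5-[(2S,3S)-6-(benzyloxy)-4-{(E)-2-[4-(benzyloxy)phenyl]ethenyl}-2-[4-(tosyloxy)phenyl]-2,3-dihydro-1-benzofuran-3-yl]-2-[4-(tosyloxy)phenyl]-2,3-dihydro-1-benzofuran-3-carboxylate | c1ccccc1COc1ccc(/C=C/c2cc(OCc3ccccc3)cc3c2[C@H](c2cc(OCc4ccccc4)c4c(c2)[C@@H](C(=O)OC)[C@H](c2ccc(OS(=O)(=O)c5ccc(C)cc5)cc2)O4)[C@@H](c2ccc(OS(=O)(=O)c4ccc(C)cc4)cc2)O3)cc1 | intermediate
25 | (2R,3R)-3-carboxylic acid corresponding to ester 24 | c1ccccc1COc1ccc(/C=C/c2cc(OCc3ccccc3)cc3c2[C@H](c2cc(OCc4ccccc4)c4c(c2)[C@@H](C(=O)O)[C@H](c2ccc(OS(=O)(=O)c5ccc(C)cc5)cc2)O4)[C@@H](c2ccc(OS(=O)(=O)c4ccc(C)cc4)cc2)O3)cc1 | intermediate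
26 | 1,3-dioxoisoindolin-2-yl ester of acid 25 | c1ccccc1COc1ccc(/C=C/c2cc(OCc3ccccc3)cc3c2[C@H](c2cc(OCc4ccccc4)c4c(c2)[C@@H](C(=O)ON6C(=O)c7ccccc7C6=O)[C@H](c2ccc(OS(=O)(=O)c5ccc(C)cc5)cc2)O4)[C@@H](c2ccc(OS(=O)(=O)c4ccc(C)cc4)cc2)O3)cc1 | intermediate
27 | 1,3-bis(benzyloxy)-5-bromobenzene | Brc1cc(OCc2ccccc2)cc(OCc2ccccc2)c1 | starting material
28 | (2S,3S)-6-(benzyloxy)-4-{(E)-2-[4-(benzyloxy)phenyl]ethenyl}-3-{(2R,3R)-7-(benzyloxy)-3-[3,5-bis(benzyloxy)phenyl]-2-[4-(tosyloxy)phenyl]-2,3-dihydro-1-benzofuran-5-yl}-2-[4-(tosyloxy)phenyl]-2,3-dihydro-1-benzofuran | c1ccccc1COc1ccc(/C=C/c2cc(OCc3ccccc3)cc3c2[C@H](c2cc(OCc4ccccc4)c4c(c2)[C@@H](c2cc(OCc5ccccc5)cc(OCc5ccccc5)c2)[C@H](c2ccc(OS(=O)(=O)c5ccc(C)cc5)cc2)O4)[C@@H](c2ccc(OS(=O)(=O)c4ccc(C)cc4)cc2)O3)cc1 | intermediate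
29 | compound 28 with both tosyloxy groups replaced by hydroxyl (penta-O-benzyl bis-phenol) | c1ccccc1COc1ccc(/C=C/c2cc(OCc3ccccc3)cc3c2[C@H](c2cc(OCc4ccccc4)c4c(c2)[C@@H](c2cc(OCc5ccccc5)cc(OCc5ccccc5)c2)[C@H](c2ccc(O)cc2)O4)[C@@H](c2ccc(O)cc2)O3)cc1 | intermediate
30 | CNP0172909.1 | Oc1ccc(/C=C/c2cc(O)cc3c2[C@H](c2cc(O)c4c(c2)[C@@H](c2cc(O)cc(O)c2)[C@H](c2ccc(O)cc2)O4)[C@@H](c2ccc(O)cc2)O3)cc1 | target

**Totals**
Total step count: 20. Longest linear sequence: 13 steps (steps 7 to 11 and 13 to 20, from (S)-naringenin).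

**Steps most likely to fail**

Step 15. The hindered C3 radical (flanked by the C4 styryl and the C2 aryl) may be captured too slowly by aryl–nickel, so that radical dimerisation or reduction and homocoupling of the aryl bromide take over; facial selectivity may also be incomplete. The fallback gives up the two-electrophile reductive manifold for a coupling with a preformed aryl nucleophile under iron catalysis; it sets out from 11 and 22 and comes back at 24. Magnesium insertion into 11 in the presence of LiCl and ZnCl2 (THF, 25 °C) would give [(2R,3R)-7-(benzyloxy)-3-(methoxycarbonyl)-2-[4-(tosyloxy)phenyl]-2,3-dihydro-1-benzofuran-5-yl]zinc chloride F1. Acid 22 would be esterified with N-hydroxytetrachlorophthalimide and DIC to the tetrachloro redox-active ester F2. Fe(acac)3 with 1,2-bis(diphenylphosphino)benzene in THF would then couple F2 with F1 to give 24.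

Step 10. Ketalisation next to the peri triflate may be sluggish and the triflated ring A may migrate poorly, so that dehydrogenation to the flavone or shift of the C2 aryl competes. The fallback installs the triflate after the rearrangement instead of before it; it sets out from 14 and comes back at 18. Acetylation of 14 (Ac2O, pyridine) would give (2S)-5-acetoxy-7-(benzyloxy)-2-[4-(tosyloxy)phenyl]chroman-4-one F3. The same ring contraction on this more electron-rich substrate would give methyl (2S,3S)-4-acetoxy-6-(benzyloxy)-2-[4-(tosyloxy)phenyl]-2,3-dihydro-1-benzofuran-3-carboxylate F4. Hydrazinolysis of the aryl acetate (N2H4·H2O, THF/MeOH, 0 °C) would give methyl (2S,3S)-6-(benzyloxy)-4-hydroxy-2-[4-(tosyloxy)phenyl]-2,3-dihydro-1-benzofuran-3-carboxylate F5, whose now non-chelated phenol would be triflated (Tf2O, pyridine) to 18.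

Step 6. Dehydrogenation to the flavone, shift of the C2 aryl to give the isoflavone, or acid-mediated opening of the pyranone with loss of the C2 configuration may compete with the ring-C shift. The fallback builds the same ester by enantioselective carbene C–H insertion (forming C2′–C3′ instead); it sets out from 3 and comes back at 11. O-Alkylation of 3 with 4-(bromomethyl)phenyl 4-methylbenzenesulfonate (K2CO3, DMF) would give 4-{[2-acetyl-6-(benzyloxy)-4-bromophenoxy]methyl}phenyl 4-methylbenzenesulfonate F6. Oxidative 1,2-aryl shift of the aryl methyl ketone (PhI(OAc)2, H2SO4, HC(OMe)3) would give methyl 2-[3-(benzyloxy)-5-bromo-2-{[4-(tosyloxy)benzyl]oxy}phenyl]acetate F7. Diazo transfer (4-acetamidobenzenesulfonyl azide, DBU, MeCN) would give methyl 2-[3-(benzyloxy)-5-bromo-2-{[4-(tosyloxy)benzyl]oxy}phenyl]-2-diazoacetate F8. Intramolecular C–H insertion into the benzylic OCH2 with the chiral dirhodium carboxylate Rh2(S-PTTL)4 (or its antipode, whichever delivers 2R; toluene, −60 °C) would give methyl (2R,3S)-7-(benzyloxy)-5-bromo-2-[4-(tosyloxy)phenyl]-2,3-dihydro-1-benzofuran-3-carboxylate (cis) F9, which NaOMe in MeOH at 0 °C would epimerise at C3′ to the trans ester 11.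

**Further compounds**
F1 | step 15 | [(2R,3R)-7-(benzyloxy)-3-(methoxycarbonyl)-2-[4-(tosyloxy)phenyl]-2,3-dihydro-1-benzofuran-5-yl]zinc chloride | Cl[Zn]c1cc(OCc3ccccc3)c2c(c1)[C@@H](C(=O)OC)[C@H](c1ccc(OS(=O)(=O)c3ccc(C)cc3)cc1)O2
F2 | step 15 | 4,5,6,7-tetrachloro-1,3-dioxoisoindolin-2-yl ester of acid 22 | c1ccccc1COc1ccc(/C=C/c2cc(OCc3ccccc3)cc3c2[C@H](C(=O)ON5C(=O)c6c(Cl)c(Cl)c(Cl)c(Cl)c6C5=O)[C@@H](c2ccc(OS(=O)(=O)c4ccc(C)cc4)cc2)O3)cc1
F3 | step 10 | (2S)-5-acetoxy-7-(benzyloxy)-2-[4-(tosyloxy)phenyl]chroman-4-one | O=C1C[C@@H](c2ccc(OS(=O)(=O)c3ccc(C)cc3)cc2)Oc2cc(OCc3ccccc3)cc(OC(C)=O)c21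
F4 | step 10 | methyl (2S,3S)-4-acetoxy-6-(benzyloxy)-2-[4-(tosyloxy)phenyl]-2,3-dihydro-1-benzofuran-3-carboxylate | CC(=O)Oc1cc(OCc2ccccc2)cc2c1[C@H](C(=O)OC)[C@@H](c1ccc(OS(=O)(=O)c3ccc(C)cc3)cc1)O2
F5 | step 10 | methyl (2S,3S)-6-(benzyloxy)-4-hydroxy-2-[4-(tosyloxy)phenyl]-2,3-dihydro-1-benzofuran-3-carboxylate | Oc1cc(OCc2ccccc2)cc2c1[C@H](C(=O)OC)[C@@H](c1ccc(OS(=O)(=O)c3ccc(C)cc3)cc1)O2
F6 | step 6 | 4-{[2-acetyl-6-(benzyloxy)-4-bromophenoxy]methyl}phenyl 4-methylbenzenesulfonate | CC(=O)c1cc(Br)cc(OCc2ccccc2)c1OCc1ccc(OS(=O)(=O)c2ccc(C)cc2)cc1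
F7 | step 6 | methyl 2-[3-(benzyloxy)-5-bromo-2-{[4-(tosyloxy)benzyl]oxy}phenyl]acetate | COC(=O)Cc1cc(Br)cc(OCc2ccccc2)c1OCc1ccc(OS(=O)(=O)c2ccc(C)cc2)cc1
F8 | step 6 | methyl 2-[3-(benzyloxy)-5-bromo-2-{[4-(tosyloxy)benzyl]oxy}phenyl]-2-diazoacetate | COC(=O)C(=[N+]=[N-])c1cc(Br)cc(OCc2ccccc2)c1OCc1ccc(OS(=O)(=O)c2ccc(C)cc2)cc1
F9 | step 6 | methyl (2R,3S)-7-(benzyloxy)-5-bromo-2-[4-(tosyloxy)phenyl]-2,3-dihydro-1-benzofuran-3-carboxylate (cis) | Brc1cc(OCc3ccccc3)c2c(c1)[C@H](C(=O)OC)[C@H](c1ccc(OS(=O)(=O)c3ccc(C)cc3)cc1)O2
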